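The runs stem from a simulated flask from invented constants; the scatter is artificial.

A small charge of free catalyst, 0.40 mM in south-east and 1.5 mM in south, makes the target, and the target turns into its isomer and back, so the question here is how the product divides, not how much of it there is.

| setting | autumn | noon | south-east | south |
|---|---|---|---|---|
| starting material | 0.80 M | 0.80 M | 0.80 M | 0.80 M |
| partner | 1.4 M | 1.2 M | 1.20 M | 2.00 M |
| protic impurity | 0.80 M | 0.80 M | 0.800 M | 0.800 M |
| free catalyst | 0.40 mM | 1.1 mM | 0.40 mM | 1.5 mM |
| remark | run made earlier | run made earlier |  |  |
| time |  |  | 12 min | 20 min |

- autumn (time / min: target / %, isomer of the product / %): 0.500: 3.3, 0.1; 0.833: 5.5, 2.2; 1.33: 7.0, 2.7; 2.00: 8.3, 8.3; 4.00: 14.8, 14.1; 6.00: 21.5, 22.5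
- noon (time / min: target / %, isomer of the product / %): 0.500: 7.6, 2.3; 0.833: 11.7, 8.7; 1.50: 18.8, 13.9; 3.00: 30.0, 27.2; 6.00: 43.0, 44.8

(each reading ± 1 percentage point)

1. the winner by share of target in all that became target or isomer of the product; "neither" if no more than 2 percentage points parts them (south-east / south / neither)
2. share of target in all that became target or isomer of the product, south-east
3. share of target in all that became target or isomer of the product, south

- on the list of suspects stand: partner + free catalyst <-> catalyst intermediate A; catalyst intermediate A -> catalyst intermediate B; starting material + catalyst intermediate B -> catalyst intermediate C; catalyst intermediate C -> free catalyst + target; partner + protic impurity -> quenched reagent; target <-> isomer of the product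

Ask first what the end state must be. At their last readings the autumn run shows target 21.5% beside isomer 22.5% and the noon run 43.0% beside 44.8%, although their free catalyst differs, 0.40 mM against 1.1 mM. Pooled, they give 48.9% as the standing share, the part of c(target) in c(target) plus c(isomer of the product) once the pair has stopped shifting, and it is a reading with the scatter of those readings.

Then ask how fast it is approached, taking the rungs you can read from the fastest up. The isomer trails at first in the noon run, 2.3% against 7.6% at 0.500 min, but in the autumn run it stands level by 2.00 min, sooner than the 12 min of south-east. Making product is the slower rung: the average autumn pace, with the catalyst charge of south-east, reckons to 13.6 min for a whole charge of starting material, longer than that levelling and longer than the 12 min, so I expect south-east to be read while product is still forming. The average noon pace reckons to 6.83 min for a whole charge, shorter than the 20 min of south, and south holds more catalyst than noon. Since the autumn pair reads level sooner than that reckoned 13.6 min, I take this for thermodynamic rather than kinetic control, and my reckoning holds both flasks at 48.9%, so that they stand inside the margin of 2 percentage points.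

The forecast gives 50% for south-east, 49% for south, and neither, on the ground that “The partner and impurity levels change the yield, not the ratio.”

    partner + free catalyst ⇌ catalyst intermediate A (K = 0.514 L mol⁻¹, k = 766 L mol⁻¹ min⁻¹)
    catalyst intermediate A → catalyst intermediate B (k = 1110 min⁻¹)
    starting material + catalyst intermediate B → catalyst intermediate C (k = 1190 L mol⁻¹ min⁻¹)
    catalyst intermediate C → free catalyst + target (k = 775 min⁻¹)
    partner + protic impurity → quenched reagent (k = 0.108 L mol⁻¹ min⁻¹)
    target ⇌ isomer of the product (K = 1.10, k = 1.72 min⁻¹)

South-east gives 48.4% and south 47.6%, so the verdict is neither, with 0.80 points between them. The relaxation half-life of the pair in south-east, both ways together, is 0.211 min, short against the 12 min of the reading. Put to use, the standing share turns conversion into target: south-east has converted 64.6%, which at 48.9% makes 31.6% of the charge, and the flask holds 31.3%. The same flask as south-east with 2.0 M of partner has 16% of its starting material left at 12.0 min, which reckons to 41.1%, and it holds 40.7% of target.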